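Count the G first: you asked for a quick number on summer, and this ledger stands under your hunch.

the same everywhere: L 0.11 M

| flask | G | remark | time |
|---|---|---|---|
| amber | 0.63 equiv | run made earlier |  |
| grey | 1.5 equiv | run made earlier |  |
| winter | 0.500 equiv |  | 4.0 h |
| summer | 1.20 equiv |  | 4.0 h |

- amber (time / h: E / %, Q / %): 0.200: 5.2, 13.9; 0.667: 4.9, 4.7; 1.00: 3.1, 0.4; 1.50: 6.1, 0; 2.50: 5.5, 1.5; 3.00: 3.3, 0.6; 4.00: 4.4, 0
- grey (time / h: E / %, Q / %): 0.333: 37.3, 5.9; 0.500: 41.5, 2.3; 0.667: 41.7, 1.8; 1.00: 43.9, 0.6; 1.50: 48.5, 0; 2.50: 50.5, 0.4; 4.00: 50.5, 0.3

(each reading ± 1 percentage point)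



* which of these holds the largest part of the L at the end of winter (J / L / E / Q)
* which of these holds the largest part of the L at the end of summer (J / L / E / Q)
* how much E is there at the end of summer, in percent of the L charged

Read each L that reacts as taking one G, and each E as taking one further G. Once [G] has fallen to 0, E then equals the G charged minus the L used, both in percent of the L charged. In summer the G charged stands above the L charged by 20.0%; call this difference the surplus. So, with [G] at 0, E equals the surplus plus the L left: take the surplus as the zero of the scale, and each percent of L left lifts E by one point.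

Try this on grey, where the surplus is 50.0%. E reads 50.5% at 4.00 h, so, if [G] has fallen to 0 there, the L left in grey reads as 0.5 percentage points, inside the scatter of 1 point.

The forecast names L for winter and J for summer, and puts E in summer at 20%, within 17% to 22.5%, on the ground that “L is consumed”. My own reckoning holds the surplus as the zero of the scale, with the L left in summer still to add, so I put E in summer at or above 20.0%.

    G + Q → E + D (k = 1.80 /M/min)
    Q → Z (k = 0.0500 /min)
    G + J → E + D (k = 0.570 /M/min)
    L + G → J + D (k = 3.10 /M/min)
    L + G → Q + D (k = 2.40 /M/min)

The flask gives L as the largest holder at the end of winter, at 52.9%, and J at the end of summer, at 43.0%, with E at 25.3%. That E stands 5.3 points above the surplus of 20.0%, and summer ends with 5.32% of L left and G, its limiting reagent, at 0%. Now take a neighbouring flask, like summer but charged with 0.720 equiv of G. Its surplus is −28.0%, and with [G] at 0% and 35% of L left the ledger gives 6.73%; that flask ends with E at 6.73%.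

The data are simulated with made-up constants; scatter was added.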